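The target is cut at the bond between C2 of the γ-pyranone ring C and C1' of ring B. The key step exploits that C2–H of a 3-unsubstituted chromone, flanked by O1 and vinylogous to the C4 carbonyl, is its most acidic C–H once MgCl2 binds the carbonyl. Direct zincation there and Negishi coupling with a fully prenylated, doubly ortho-substituted ring B bromide join the two halves with all three prenyl groups in place. The bromide is drawn from symmetrical 4,5-dibromocatechol, whose bromines mark C1' and C6'. Lithiation, borylation and oxidation at C3, then MOM removal, finish the flavonol.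

Key step: step 7

Remark: the target has no stereocentre, so no stereocontrol is needed; 4,5-dibromobenzene-1,2-diol is taken as a purchasable building block (prenyl = 3-methylbut-2-en-1-yl, MOM = methoxymethyl, TMP = 2,2,6,6-tetramethylpiperidide, SPhos = 2-dicyclohexylphosphino-2',6'-dimethoxybiphenyl).

Step 1
Reactants: 1 2,4,6-trihydroxyacetophenone
Product: 2 1-[2,4,6-trihydroxy-3-(3-methylbut-2-en-1-yl)phenyl]ethan-1-one
Conditions: prenyl bromide (1.0 equiv), DBU, THF, 0 °C → rt
Reagents that add atoms: prenyl bromide, CC(C)=CCBr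
Why: Friedel–Crafts-type C-alkylation of the phloroglucinol phenoxide: the soft ring carbon attacks the primary allylic bromide in an SN2 reaction, both free ring positions are equivalent, and keeping the bromide limiting should hold back double and O-alkylation.

Step 2
Reactants: 2 1-[2,4,6-trihydroxy-3-(3-methylbut-2-en-1-yl)phenyl]ethan-1-one
Product: 3 1-[2-hydroxy-4,6-bis(methoxymethoxy)-3-(3-methylbut-2-en-1-yl)phenyl]ethan-1-one
Conditions: MOMCl (2.1 equiv), i-Pr2NEt, CH2Cl2, 0 °C
Reagents that add atoms: chloromethyl methyl ether (MOMCl), COCCl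
Why: MOM ether formation (Williamson-type alkylation) should take the unchelated 4-OH and the less hindered 6-OH, while the 2-OH, held in a hydrogen bond to the acetyl group and crowded by the prenyl group, stays free and so becomes the ring oxygen O1 next to C8.

Step 3
Reactants: 3 1-[2-hydroxy-4,6-bis(methoxymethoxy)-3-(3-methylbut-2-en-1-yl)phenyl]ethan-1-one
Product: 5 5,7-bis(methoxymethoxy)-8-(3-methylbut-2-en-1-yl)-4H-chromen-4-one, via enaminone 4 (not isolated)
Conditions: DMF-DMA, toluene, 95 °C; then AcOH, 60 °C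
Reagents that add atoms: N,N-dimethylformamide dimethyl acetal (DMF-DMA), COC(OC)N(C)C
Why: Enaminone route to chromones: condensation of the methyl ketone with the amide acetal gives enaminone 4, and under mild acid the free phenol adds to its β-carbon in a conjugate addition and expels dimethylamine, which closes ring C with C2 and C3 unsubstituted and leaves the MOM ethers intact.

Step 4
Reactants: 6 4,5-dibromobenzene-1,2-diol
Product: 7 1,2-dibromo-4,5-bis(methoxymethoxy)benzene
Conditions: MOMCl (2.3 equiv), i-Pr2NEt, CH2Cl2, 0 °C → rt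
Reagents that add atoms: chloromethyl methyl ether (MOMCl), COCCl
Why: Twofold MOM ether formation (Williamson-type alkylation) masks the catechol against the organometallic steps that follow and leaves a symmetrical dibromide in which the two bromines stand at the later C1' and C6'.

Step 5
Reactants: 7 1,2-dibromo-4,5-bis(methoxymethoxy)benzene
Product: 9 1-bromo-4,5-bis(methoxymethoxy)-2-(3-methylbut-2-en-1-yl)benzene, via arylmagnesium chloride 8 (not isolated)
Conditions: i-PrMgCl·LiCl (1.05 equiv), THF, −15 °C; then CuI (10 mol%), prenyl bromide, −15 °C → rt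
Reagents that add atoms: prenyl bromide, CC(C)=CCBr
Why: Bromine–magnesium exchange on the symmetrical dibromide should stop after one exchange because the aryl Grignard formed is far less prone to a second one, the ortho-bromo Grignard is stable at this temperature, and copper-catalysed allylic substitution at the primary carbon of prenyl bromide gives the linear prenyl arene.

Step 6
Reactants: 9 1-bromo-4,5-bis(methoxymethoxy)-2-(3-methylbut-2-en-1-yl)benzene
Product: 12 4-bromo-1,2-bis(methoxymethoxy)-3,5-bis(3-methylbut-2-en-1-yl)benzene, via aryllithium 10 (not isolated), via arylcopper 11 (not isolated)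
Conditions: LiN(i-Pr)2, THF, −78 °C; CuBr·SMe2 (1.1 equiv), −78 → −40 °C; prenyl bromide, → 0 °C
Reagents that add atoms: prenyl bromide, CC(C)=CCBr
Why: Directed ortho-metalation: the C–H flanked by bromine and a MOM ether is the most acidic one and is removed by the amide base at −78 °C, where the ortho-bromo aryllithium does not lose LiBr, and transmetalation to copper followed by SN2 allylation with prenyl bromide places the second prenyl group at C2'.

Step 7
Reactants: 5 5,7-bis(methoxymethoxy)-8-(3-methylbut-2-en-1-yl)-4H-chromen-4-one; 12 4-bromo-1,2-bis(methoxymethoxy)-3,5-bis(3-methylbut-2-en-1-yl)benzene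
Product: 14 2-[3,4-bis(methoxymethoxy)-2,6-bis(3-methylbut-2-en-1-yl)phenyl]-5,7-bis(methoxymethoxy)-8-(3-methylbut-2-en-1-yl)-4H-chromen-4-one, via bis(chromon-2-yl)zinc 13 (not isolated)
Conditions: 5, TMP2Zn·2MgCl2·2LiCl (0.6 equiv), THF, −30 °C; then 12, Pd(OAc)2 (5 mol%), SPhos (10 mol%), 55 °C
Reagents that add atoms: none
Why: MgCl2 from the base binds the C4 carbonyl (chelated by the 5-O-MOM oxygen) and so acidifies the vinylogous C2–H next to O1, which the zinc amide removes to give diorganozinc 13; oxidative addition of bromide 12 to zerovalent palladium, transmetalation from zinc and reductive elimination then form the C2–C1' bond. The closest known reaction type is the Lewis-acid-triggered C2 zincation of chromones followed by Negishi coupling to flavones. No ring is closed and no stereocentre is formed. The step needs site selectivity for C2–H over C3–H, the C6–H between the two MOM ethers and the benzylic-allylic CH2 of the prenyl group: the zinc amide is too mild for plain arene or allylic C–H bonds, and MgCl2 complexation steers it from C3 to C2. It also needs coupling at a bromide flanked by two CH2 groups, for which the bulky, electron-rich biaryl phosphine SPhos is chosen, while the prenyl alkenes should stay out because insertion into the aryl–palladium bond would require a 4-exo or 5-endo closure.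

Step 8
Reactants: 14 2-[3,4-bis(methoxymethoxy)-2,6-bis(3-methylbut-2-en-1-yl)phenyl]-5,7-bis(methoxymethoxy)-8-(3-methylbut-2-en-1-yl)-4H-chromen-4-one
Product: 17 2-[3,4-bis(methoxymethoxy)-2,6-bis(3-methylbut-2-en-1-yl)phenyl]-3-hydroxy-5,7-bis(methoxymethoxy)-8-(3-methylbut-2-en-1-yl)-4H-chromen-4-one, via 3-lithioflavone 15 (not isolated), via dimethyl boronate 16 (not isolated)
Conditions: LiN(i-Pr)2, THF, −78 °C; B(OMe)3, −78 → 0 °C; then AcOH, H2O2 (30% aq.), 0 °C
Reagents that add atoms: hydrogen peroxide, OO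
Why: Deprotonation of the flavone at C3 (the only C–H of ring C, next to the carbonyl that guides the base), borylation and boronate oxidation with 1,2-shift of C3 from boron to oxygen give the flavonol, and the nucleophilic peroxide should leave the unactivated prenyl alkenes untouched.

Step 9
Reactants: 17 2-[3,4-bis(methoxymethoxy)-2,6-bis(3-methylbut-2-en-1-yl)phenyl]-3-hydroxy-5,7-bis(methoxymethoxy)-8-(3-methylbut-2-en-1-yl)-4H-chromen-4-one
Product: 18 Petalostemumol G
Conditions: HCl (3 M aq.), MeOH, 40 °C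
Reagents that add atoms: none
Why: Acid-catalysed acetal cleavage (transacetalisation to dimethoxymethane) removes the four MOM ethers, and dilute acid at mild temperature should keep the freed ortho phenols from adding to the prenyl alkenes.

Compound list
1 | 2,4,6-trihydroxyacetophenone | CC(=O)c1c(O)cc(O)cc1O | starting material
2 | 1-[2,4,6-trihydroxy-3-(3-methylbut-2-en-1-yl)phenyl]ethan-1-one | CC(=O)c1c(O)cc(O)c(CC=C(C)C)c1O | intermediate
3 | 1-[2-hydroxy-4,6-bis(methoxymethoxy)-3-(3-methylbut-2-en-1-yl)phenyl]ethan-1-one | CC(=O)c1c(O)c(CC=C(C)C)c(OCOC)cc1OCOC | intermediate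
4 | (E)-3-(dimethylamino)-1-[2-hydroxy-4,6-bis(methoxymethoxy)-3-(3-methylbut-2-en-1-yl)phenyl]prop-2-en-1-one (enaminone) | CN(C)/C=C/C(=O)c1c(O)c(CC=C(C)C)c(OCOC)cc1OCOC | intermediate
5 | 5,7-bis(methoxymethoxy)-8-(3-methylbut-2-en-1-yl)-4H-chromen-4-one | O=c1ccoc2c(CC=C(C)C)c(OCOC)cc(OCOC)c12 | intermediate
6 | 4,5-dibromobenzene-1,2-diol | Oc1cc(Br)c(Br)cc1O | starting material
7 | 1,2-dibromo-4,5-bis(methoxymethoxy)benzene | COCOc1cc(Br)c(Br)cc1OCOC | intermediate
8 | [2-bromo-4,5-bis(methoxymethoxy)phenyl]magnesium chloride | COCOc1cc(Br)c([Mg]Cl)cc1OCOC | intermediate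
9 | 1-bromo-4,5-bis(methoxymethoxy)-2-(3-methylbut-2-en-1-yl)benzene | COCOc1cc(Br)c(CC=C(C)C)cc1OCOC | intermediate
10 | [2-bromo-5,6-bis(methoxymethoxy)-3-(3-methylbut-2-en-1-yl)phenyl]lithium | COCOc1cc(CC=C(C)C)c(Br)c([Li])c1OCOC | intermediate
11 | [2-bromo-5,6-bis(methoxymethoxy)-3-(3-methylbut-2-en-1-yl)phenyl]copper | COCOc1cc(CC=C(C)C)c(Br)c([Cu])c1OCOC | intermediate
12 | 4-bromo-1,2-bis(methoxymethoxy)-3,5-bis(3-methylbut-2-en-1-yl)benzene | COCOc1cc(CC=C(C)C)c(Br)c(CC=C(C)C)c1OCOC | intermediate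
13 | bis[5,7-bis(methoxymethoxy)-8-(3-methylbut-2-en-1-yl)-4-oxo-4H-chromen-2-yl]zinc | O=c1cc([Zn]c2cc(=O)c3c(OCOC)cc(OCOC)c(CC=C(C)C)c3o2)oc2c(CC=C(C)C)c(OCOC)cc(OCOC)c12 | intermediate
14 | 2-[3,4-bis(methoxymethoxy)-2,6-bis(3-methylbut-2-en-1-yl)phenyl]-5,7-bis(methoxymethoxy)-8-(3-methylbut-2-en-1-yl)-4H-chromen-4-one | CC(C)=CCc1cc(OCOC)c(OCOC)c(CC=C(C)C)c1-c1cc(=O)c2c(OCOC)cc(OCOC)c(CC=C(C)C)c2o1 | intermediate
15 | 3-lithio derivative of 14 | CC(C)=CCc1cc(OCOC)c(OCOC)c(CC=C(C)C)c1-c1oc2c(CC=C(C)C)c(OCOC)cc(OCOC)c2c(=O)c1[Li] | intermediate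
16 | dimethyl {2-[3,4-bis(methoxymethoxy)-2,6-bis(3-methylbut-2-en-1-yl)phenyl]-5,7-bis(methoxymethoxy)-8-(3-methylbut-2-en-1-yl)-4-oxo-4H-chromen-3-yl}boronate | CC(C)=CCc1cc(OCOC)c(OCOC)c(CC=C(C)C)c1-c1oc2c(CC=C(C)C)c(OCOC)cc(OCOC)c2c(=O)c1B(OC)OC | intermediate
17 | 2-[3,4-bis(methoxymethoxy)-2,6-bis(3-methylbut-2-en-1-yl)phenyl]-3-hydroxy-5,7-bis(methoxymethoxy)-8-(3-methylbut-2-en-1-yl)-4H-chromen-4-one | CC(C)=CCc1cc(OCOC)c(OCOC)c(CC=C(C)C)c1-c1oc2c(CC=C(C)C)c(OCOC)cc(OCOC)c2c(=O)c1O | intermediate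
18 | Petalostemumol G, 2-[3,4-dihydroxy-2,6-bis(3-methylbut-2-en-1-yl)phenyl]-3,5,7-trihydroxy-8-(3-methylbut-2-en-1-yl)-4H-chromen-4-one | CC(C)=CCc1cc(O)c(O)c(CC=C(C)C)c1-c1oc2c(CC=C(C)C)c(O)cc(O)c2c(=O)c1O | target

Total step count: 9. Longest linear sequence: 6 steps (steps 1 to 3 or steps 4 to 6, then steps 7 to 9).

Steps most likely to fail

Step 7 (key step). The coupling may stall at transmetalation or reductive elimination on the palladium centre that carries the doubly ortho-substituted aryl group, so that protodezincation of 13 and reduction of 12 take over. The fallback sets out from 12 and 5 and comes back at 14; it reverses the polarity and replaces the cross-coupling by a conjugate addition. Bromide 12 is converted with Mg turnings and LiCl in THF into [3,4-bis(methoxymethoxy)-2,6-bis(3-methylbut-2-en-1-yl)phenyl]magnesium bromide F1. Under CuBr·SMe2 catalysis with Me3SiCl (THF, −78 → −20 °C), F1 should add to C2 of chromone 5 and give the racemic silyl enol ether 2-[3,4-bis(methoxymethoxy)-2,6-bis(3-methylbut-2-en-1-yl)phenyl]-5,7-bis(methoxymethoxy)-8-(3-methylbut-2-en-1-yl)-4-(trimethylsilyloxy)-2H-chromene F2. Saegusa–Ito oxidation (Pd(OAc)2, 1.0 equiv, MeCN, rt) then restores the C2=C3 double bond and leads to flavone 14.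

Step 8. The amide base may remove a benzylic-allylic CH2 proton of a prenyl group or the C6–H in place of C3–H, or add to C2, so that the peroxide step meets a mixture of boron species. The fallback sets out from chromone 5 and comes back at target 18; it installs the C3 oxygen before the coupling.
- Nucleophilic epoxidation of 5 (H2O2, NaOH, MeOH, 0 °C) should give racemic 2,3-epoxy-5,7-bis(methoxymethoxy)-8-(3-methylbut-2-en-1-yl)chroman-4-one F3.
- Pyridinium p-toluenesulfonate in CH2Cl2 should open the epoxide at C2 and, after loss of the C3 proton, give 3-hydroxy-5,7-bis(methoxymethoxy)-8-(3-methylbut-2-en-1-yl)-4H-chromen-4-one F4.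
- MOMCl and i-Pr2NEt give 3,5,7-tris(methoxymethoxy)-8-(3-methylbut-2-en-1-yl)-4H-chromen-4-one F5.
- Its only C–H on ring C, at C2, is zincated with TMP2Zn·2MgCl2·2LiCl to bis[3,5,7-tris(methoxymethoxy)-8-(3-methylbut-2-en-1-yl)-4-oxo-4H-chromen-2-yl]zinc F6.
- Coupling with 12 (Pd(OAc)2, SPhos, THF, 55 °C) gives 2-[3,4-bis(methoxymethoxy)-2,6-bis(3-methylbut-2-en-1-yl)phenyl]-3,5,7-tris(methoxymethoxy)-8-(3-methylbut-2-en-1-yl)-4H-chromen-4-one F7.
- The conditions of step 9 then remove all five MOM groups and give 18.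

Step 2. MOM transfer may take the 2-OH in place of the 6-OH, or give mixtures, which would send the prenyl group to C6 of the chromone. The fallback sets out from 1 and comes back at 5, replacing steps 1 to 3; it brings the prenyl group to C8 by a para-Claisen–Cope sequence in which no regiochemical choice between the two ortho hydroxyls arises.
- Compound 1 with MOMCl (1.0 equiv) and K2CO3 in acetone gives 1-[2,6-dihydroxy-4-(methoxymethoxy)phenyl]ethan-1-one F8.
- DMF-DMA forms (E)-3-(dimethylamino)-1-[2,6-dihydroxy-4-(methoxymethoxy)phenyl]prop-2-en-1-one F9, which on treatment with AcOH closes through either hydroxyl to the same 5-hydroxy-7-(methoxymethoxy)-4H-chromen-4-one F10.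
- Prenyl bromide and K2CO3 in DMF give 7-(methoxymethoxy)-5-[(3-methylbut-2-en-1-yl)oxy]-4H-chromen-4-one F11.
- With Eu(fod)3 (10 mol%) in CHCl3 at 60 °C, aromatic Claisen rearrangement to C6 should give the dienone 7-(methoxymethoxy)-6-(2-methylbut-3-en-2-yl)-6H-chromene-4,5-dione F12. Cope rearrangement to C8 and tautomerisation then give 5-hydroxy-7-(methoxymethoxy)-8-(3-methylbut-2-en-1-yl)-4H-chromen-4-one F13.
- NaH and MOMCl in DMF lead to 5.

Further compounds
F1 | step 7 | [3,4-bis(methoxymethoxy)-2,6-bis(3-methylbut-2-en-1-yl)phenyl]magnesium bromide | COCOc1cc(CC=C(C)C)c([Mg]Br)c(CC=C(C)C)c1OCOC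
F2 | step 7 | 2-[3,4-bis(methoxymethoxy)-2,6-bis(3-methylbut-2-en-1-yl)phenyl]-5,7-bis(methoxymethoxy)-8-(3-methylbut-2-en-1-yl)-4-(trimethylsilyloxy)-2H-chromene (racemic) | C[Si](C)(C)OC1=CC(c2c(CC=C(C)C)cc(OCOC)c(OCOC)c2CC=C(C)C)Oc2c(CC=C(C)C)c(OCOC)cc(OCOC)c21
F3 | step 8 | 2,3-epoxy-5,7-bis(methoxymethoxy)-8-(3-methylbut-2-en-1-yl)chroman-4-one (racemic, cis-fused) | O=C1C2OC2Oc2c(CC=C(C)C)c(OCOC)cc(OCOC)c12
F4 | step 8 | 3-hydroxy-5,7-bis(methoxymethoxy)-8-(3-methylbut-2-en-1-yl)-4H-chromen-4-one | O=c1c(O)coc2c(CC=C(C)C)c(OCOC)cc(OCOC)c12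
F5 | step 8 | 3,5,7-tris(methoxymethoxy)-8-(3-methylbut-2-en-1-yl)-4H-chromen-4-one | O=c1c(OCOC)coc2c(CC=C(C)C)c(OCOC)cc(OCOC)c12
F6 | step 8 | bis[3,5,7-tris(methoxymethoxy)-8-(3-methylbut-2-en-1-yl)-4-oxo-4H-chromen-2-yl]zinc | COCOc1c([Zn]c2oc3c(CC=C(C)C)c(OCOC)cc(OCOC)c3c(=O)c2OCOC)oc2c(CC=C(C)C)c(OCOC)cc(OCOC)c2c1=O
F7 | step 8 | 2-[3,4-bis(methoxymethoxy)-2,6-bis(3-methylbut-2-en-1-yl)phenyl]-3,5,7-tris(methoxymethoxy)-8-(3-methylbut-2-en-1-yl)-4H-chromen-4-one | CC(C)=CCc1cc(OCOC)c(OCOC)c(CC=C(C)C)c1-c1oc2c(CC=C(C)C)c(OCOC)cc(OCOC)c2c(=O)c1OCOC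
F8 | step 2 | 1-[2,6-dihydroxy-4-(methoxymethoxy)phenyl]ethan-1-one | CC(=O)c1c(O)cc(OCOC)cc1O
F9 | step 2 | (E)-3-(dimethylamino)-1-[2,6-dihydroxy-4-(methoxymethoxy)phenyl]prop-2-en-1-one | CN(C)/C=C/C(=O)c1c(O)cc(OCOC)cc1O
F10 | step 2 | 5-hydroxy-7-(methoxymethoxy)-4H-chromen-4-one | O=c1ccoc2cc(OCOC)cc(O)c12
F11 | step 2 | 7-(methoxymethoxy)-5-[(3-methylbut-2-en-1-yl)oxy]-4H-chromen-4-one | O=c1ccoc2cc(OCOC)cc(OCC=C(C)C)c12
F12 | step 2 | 7-(methoxymethoxy)-6-(2-methylbut-3-en-2-yl)-6H-chromene-4,5-dione (racemic) | O=C1C=COC2=C1C(=O)C(C(C)(C)C=C)C(OCOC)=C2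
F13 | step 2 | 5-hydroxy-7-(methoxymethoxy)-8-(3-methylbut-2-en-1-yl)-4H-chromen-4-one | O=c1ccoc2c(CC=C(C)C)c(OCOC)cc(O)c12
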